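**Plan**

1. Target numbering: lactone O1, C2 (C=O), C3 (quaternary; OH and 4-hydroxy-3-methoxybenzyl), C4 (H and 3,4-dimethoxybenzyl), C5 (CH2). The retrosynthesis first masks both hydroxyls as benzyl ethers and raises the benzylic CH2 on C3 to an aryl ketone.
2. It then cuts C2–C3 and O1–C5 together. This takes out CO2 and leaves an acyclic α-benzyloxy γ-chloro aryl ketone.
3. Enabling feature: C3 lies between the benzylic carbon (as C=O it makes C3–H the only acidic C–H, so C3 becomes an enolate carbon) and, through C4, the ring CH2 C5 (as CH2Cl an electrophile). The C and one O of CO2 bridge this 1,3 nucleophile/electrophile pair and close the five-membered ring O1–C2–C3–C4–C5.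
4. The chloro ketone comes from aryllithium opening of an α-benzyloxy-β-(3,4-dimethoxybenzyl)butyrolactone, whose carbonyl carbon becomes the benzylic carbon; that lactone comes from an Evans alkylation and an enolate hydroxylation.
5. Forward order: acyl oxazolidinone, alkylation, first (sacrificial) lactone, hydroxylation, benzylation, aryllithium opening, chloride, CO2 annulation to the final lactone, ketone reduction, hydrogenolysis.
6. Stereochemistry: C4 (S) from the auxiliary-controlled alkylation. C3 (S) from the CO2 annulation, where reversible carboxylation and a diastereo-differentiating ring closure should place the aroyl group trans to the C4 benzyl group; the epimers of the precursor at the alkoxy carbon converge.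

Key step: step 8

Remark: the intermediates from the hydroxylation to the chloro ketone are drawn as the epimer expected to predominate at the oxygen-bearing carbon; that carbon becomes planar in the key step, so its configuration does not matter. The hydroxy ketone is drawn open-chain although it may rest partly as its cyclic hemiketal.

**Step 1**
Reactants: 1 3-(3,4-dimethoxyphenyl)propanoic acid; 2 (S)-4-benzyl-1,3-oxazolidin-2-one
Product: 4 (4S)-4-benzyl-3-[3-(3,4-dimethoxyphenyl)propanoyl]-1,3-oxazolidin-2-one, via mixed pivalic anhydride 3 (not isolated)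
Conditions: PivCl, Et3N, THF, −20 °C; then 2, LiCl, rt
Reagents that add atoms: none
Why: N-acylation of the oxazolidinone through the mixed anhydride (LiCl/Et3N protocol) should attach the auxiliary without a strong base; no stereocentre is formed.

**Step 2**
Reactants: 4 (4S)-4-benzyl-3-[3-(3,4-dimethoxyphenyl)propanoyl]-1,3-oxazolidin-2-one; 5 tert-butyl bromoacetate
Product: 7 tert-butyl (3R)-4-[(4S)-4-benzyl-2-oxo-1,3-oxazolidin-3-yl]-3-[(3,4-dimethoxyphenyl)methyl]-4-oxobutanoate, via sodium Z-enolate 6 (not isolated)
Conditions: NaHMDS, THF, −78 °C; then 5, −78 → −40 °C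
Reagents that add atoms: none
Why: Evans asymmetric alkylation, in which the bromoacetate enters the chelated Z-enolate on the face opposite the benzyl group of the auxiliary and so sets the (R) centre that becomes C4 (S) of the target.

**Step 3**
Reactants: 7 tert-butyl (3R)-4-[(4S)-4-benzyl-2-oxo-1,3-oxazolidin-3-yl]-3-[(3,4-dimethoxyphenyl)methyl]-4-oxobutanoate
Product: 9 (4R)-4-[(3,4-dimethoxyphenyl)methyl]oxolan-2-one, via hydroxy tert-butyl ester 8 (not isolated)
Conditions: LiBH4, MeOH (1 equiv), THF, 0 °C; then TsOH·H2O (cat.), toluene, 80 °C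
Reagents that add atoms: none
Why: LiBH4 should reduce the activated imide carbonyl in preference to the tert-butyl ester (reductive auxiliary removal), and acid-catalysed lactonisation of the γ-hydroxy ester then closes the ring without touching the stereocentre.

**Step 4**
Reactants: 9 (4R)-4-[(3,4-dimethoxyphenyl)methyl]oxolan-2-one
Product: 11 (3R,4S)-3-hydroxy-4-[(3,4-dimethoxyphenyl)methyl]oxolan-2-one, via sodium lactone enolate 10 (not isolated)
Conditions: NaHMDS, THF, −78 °C; then (±)-trans-2-(phenylsulfonyl)-3-phenyloxaziridine, −78 °C; aq. NH4Cl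
Reagents that add atoms: 2-(phenylsulfonyl)-3-phenyloxaziridine (Davis oxaziridine), O=S(=O)(N1OC1c1ccccc1)c1ccccc1
Why: Davis enolate hydroxylation, in which oxygen should be delivered anti to the C4 substituent (3,4-trans), although the configuration of this carbon is erased in step 8.

**Step 5**
Reactants: 11 (3R,4S)-3-hydroxy-4-[(3,4-dimethoxyphenyl)methyl]oxolan-2-one
Product: 12 (3R,4S)-3-(benzyloxy)-4-[(3,4-dimethoxyphenyl)methyl]oxolan-2-one
Conditions: BnBr, Ag2O, CH2Cl2, rt, dark
Reagents that add atoms: benzyl bromide, BrCc1ccccc1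
Why: silver oxide-mediated O-benzylation of an α-hydroxy ester is non-basic and should leave the lactone closed; the benzyl ether is small at oxygen, inert to aryllithium and KHMDS, and falls in the final hydrogenolysis.

**Step 6**
Reactants: 12 (3R,4S)-3-(benzyloxy)-4-[(3,4-dimethoxyphenyl)methyl]oxolan-2-one; 13 1-(benzyloxy)-4-bromo-2-methoxybenzene
Product: 15 (2R,3S)-2-(benzyloxy)-1-[4-(benzyloxy)-3-methoxyphenyl]-3-[(3,4-dimethoxyphenyl)methyl]-4-hydroxybutan-1-one, via aryllithium 14 (not isolated)
Conditions: 13, n-BuLi, THF, −78 °C; then 12, −78 °C; AcOH, −78 °C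
Reagents that add atoms: none
Why: bromine–lithium exchange followed by single addition of the aryllithium to the lactone carbonyl, whose tetrahedral lithium lactolate (chelated by the α-benzyloxy group, as in aryllithium additions to benzyl-protected aldonolactones) should survive at −78 °C and release the aryl ketone and the primary alcohol only on quench.

**Step 7**
Reactants: 15 (2R,3S)-2-(benzyloxy)-1-[4-(benzyloxy)-3-methoxyphenyl]-3-[(3,4-dimethoxyphenyl)methyl]-4-hydroxybutan-1-one
Product: 17 (2R,3R)-2-(benzyloxy)-1-[4-(benzyloxy)-3-methoxyphenyl]-4-chloro-3-[(3,4-dimethoxyphenyl)methyl]butan-1-one, via primary mesylate 16 (not isolated)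
Conditions: MsCl, Et3N, CH2Cl2, −10 °C; then LiCl, DMF, 40 °C
Reagents that add atoms: lithium chloride, [Li+].[Cl-]
Why: sulfonylation of the primary alcohol of the open-chain form and SN2 exchange by chloride should give a γ-chloro ketone that cannot eliminate by E1cB (the leaving group is not β to the carbonyl) and that is inert to a cold enolate.

**Step 8**
Reactants: 17 (2R,3R)-2-(benzyloxy)-1-[4-(benzyloxy)-3-methoxyphenyl]-4-chloro-3-[(3,4-dimethoxyphenyl)methyl]butan-1-one; 18 carbon dioxide
Product: 21 (3R,4S)-3-(benzyloxy)-3-[4-(benzyloxy)-3-methoxybenzoyl]-4-[(3,4-dimethoxyphenyl)methyl]oxolan-2-one, via potassium enolate 19 (not isolated), via potassium keto carboxylate 20 (not isolated)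
Conditions: KHMDS, THF, −78 °C; CO2 (1 atm, dry), −78 °C; then DMF, 18-crown-6 (cat.), CO2 (1 atm), 50 °C
Reagents that add atoms: none
Why: Proposed new method: KHMDS removes the only acidic C–H of 17 (the benzyloxy methine next to the aryl ketone) to give enolate 19, whose fully substituted carbon captures CO2 as the β-keto carboxylate 20, and on warming in DMF the carboxylate oxygen displaces the primary chloride, so that the C–C(=O) and O–CH2 bonds form in one flask and the labile carboxyl group is locked as the lactone. The closest known reaction types are the C-carboxylation of ketone enolates with CO2 with in situ O-alkylation to β-keto esters and the base/CO2 carboxylation–cyclisation cascades of alkynyl ketones to γ-lactones; new here are the sp3 electrophile, the alkoxy-substituted quaternary carbon and the stereochemical funnel. The lactone ring closes by 5-exo-tet O-alkylation. The quaternary centre should be set not in the carboxylation, which for a β-keto carboxylate with a quaternary α-carbon is expected to be reversible under CO2 at 50 °C, but in the slower ring closure (Curtin–Hammett control), where the existing centre carrying the 3,4-dimethoxybenzyl group lies in the forming ring and the large aroyl group should take the side trans to it, leaving the benzyloxy group cis as the target requires; both epimers of 17 at the benzyloxy carbon and both enolate geometries converge. The step needs C- over O-carboxylation and carboxylate closure over enolate alkylation (3-exo-tet to a cyclopropane or O-alkylation to a dihydrofuran): O-carboxylation is reversible and unproductive, the chloride is inert to the enolate at −78 °C, and at 50 °C the CO2 atmosphere should keep the free enolate at a trace level while the deliberately slow chloride leaving group gives the carboxylates time to equilibrate.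

**Step 9**
Reactants: 21 (3R,4S)-3-(benzyloxy)-3-[4-(benzyloxy)-3-methoxybenzoyl]-4-[(3,4-dimethoxyphenyl)methyl]oxolan-2-one
Product: 22 (3R,4S)-3-(benzyloxy)-3-{[4-(benzyloxy)-3-methoxyphenyl](hydroxy)methyl}-4-[(3,4-dimethoxyphenyl)methyl]oxolan-2-one (both carbinol epimers)
Conditions: NaBH4, CeCl3·7H2O, MeOH–THF, −40 → −10 °C
Reagents that add atoms: none
Why: Luche-type reduction should take the ketone in preference to the lactone at low temperature, with cerium tempering the alkoxide basicity that could cleave the non-enolisable β-keto lactone; the new carbinol centre is removed in step 10, so its configuration is irrelevant.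

**Step 10**
Reactants: 22 (3R,4S)-3-(benzyloxy)-3-{[4-(benzyloxy)-3-methoxyphenyl](hydroxy)methyl}-4-[(3,4-dimethoxyphenyl)methyl]oxolan-2-one
Product: 23 trachelogenin, (3S,4S)-4-[(3,4-dimethoxyphenyl)methyl]-3-hydroxy-3-[(4-hydroxy-3-methoxyphenyl)methyl]oxolan-2-one
Conditions: H2 (3 atm), 10% Pd/C, EtOAc–AcOH, 40 °C
Reagents that add atoms: none
Why: catalytic hydrogenolysis should cleave the electron-rich benzylic C–OH (as for the benzylic hydroxyl of 7-hydroxy lignan lactones) and both benzyl ethers in one operation, while the tertiary alcohol and the lactone C–O are not benzylic and no stereocentre is touched.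

**Compound list**

1 | 3-(3,4-dimethoxyphenyl)propanoic acid | COc1ccc(CCC(=O)O)cc1OC | starting material
2 | (S)-4-benzyl-1,3-oxazolidin-2-one | O=C1N[C@@H](Cc2ccccc2)CO1 | starting material
3 | 3-(3,4-dimethoxyphenyl)propanoic pivalic anhydride | COc1ccc(CCC(=O)OC(=O)C(C)(C)C)cc1OC | intermediate
4 | (4S)-4-benzyl-3-[3-(3,4-dimethoxyphenyl)propanoyl]-1,3-oxazolidin-2-one | COc1ccc(CCC(=O)N2[C@@H](Cc3ccccc3)COC2=O)cc1OC | intermediate
5 | tert-butyl bromoacetate | CC(C)(C)OC(=O)CBr | starting material
6 | sodium (Z)-enolate of 4 | COc1ccc(C/C=C(\[O-])N2[C@@H](Cc3ccccc3)COC2=O)cc1OC.[Na+] | intermediate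
7 | tert-butyl (3R)-4-[(4S)-4-benzyl-2-oxo-1,3-oxazolidin-3-yl]-3-[(3,4-dimethoxyphenyl)methyl]-4-oxobutanoate | O=C([C@@H](CC(=O)OC(C)(C)C)Cc1ccc(OC)c(OC)c1)N1[C@@H](Cc2ccccc2)COC1=O | intermediate
8 | tert-butyl (3R)-3-[(3,4-dimethoxyphenyl)methyl]-4-hydroxybutanoate | OC[C@@H](CC(=O)OC(C)(C)C)Cc1ccc(OC)c(OC)c1 | intermediate
9 | (4R)-4-[(3,4-dimethoxyphenyl)methyl]oxolan-2-one | O=C1C[C@@H](Cc2ccc(OC)c(OC)c2)CO1 | intermediate
10 | sodium enolate of 9 | [Na+].[O-]C1=C[C@@H](Cc2ccc(OC)c(OC)c2)CO1 | intermediate
11 | (3R,4S)-3-hydroxy-4-[(3,4-dimethoxyphenyl)methyl]oxolan-2-one | O[C@H]1C(=O)OC[C@@H]1Cc1ccc(OC)c(OC)c1 | intermediate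
12 | (3R,4S)-3-(benzyloxy)-4-[(3,4-dimethoxyphenyl)methyl]oxolan-2-one | O([C@H]1C(=O)OC[C@@H]1Cc1ccc(OC)c(OC)c1)Cc1ccccc1 | intermediate
13 | 1-(benzyloxy)-4-bromo-2-methoxybenzene | COc1cc(Br)ccc1OCc1ccccc1 | starting material
14 | [4-(benzyloxy)-3-methoxyphenyl]lithium | [Li]c1ccc(OCc2ccccc2)c(OC)c1 | intermediate
15 | (2R,3S)-2-(benzyloxy)-1-[4-(benzyloxy)-3-methoxyphenyl]-3-[(3,4-dimethoxyphenyl)methyl]-4-hydroxybutan-1-one | O(Cc1ccccc1)[C@H]([C@H](CO)Cc1ccc(OC)c(OC)c1)C(=O)c1ccc(OCc2ccccc2)c(OC)c1 | intermediate
16 | primary methanesulfonate of 15 | O(Cc1ccccc1)[C@H]([C@H](COS(C)(=O)=O)Cc1ccc(OC)c(OC)c1)C(=O)c1ccc(OCc2ccccc2)c(OC)c1 | intermediate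
17 | (2R,3R)-2-(benzyloxy)-1-[4-(benzyloxy)-3-methoxyphenyl]-4-chloro-3-[(3,4-dimethoxyphenyl)methyl]butan-1-one | O(Cc1ccccc1)[C@H]([C@H](CCl)Cc1ccc(OC)c(OC)c1)C(=O)c1ccc(OCc2ccccc2)c(OC)c1 | intermediate
18 | carbon dioxide | O=C=O | starting material
19 | potassium enolate of 17 (either geometry) | [K+].[O-]C(=C(OCc1ccccc1)[C@H](CCl)Cc1ccc(OC)c(OC)c1)c1ccc(OCc2ccccc2)c(OC)c1 | intermediate
20 | potassium 2-(benzyloxy)-2-[4-(benzyloxy)-3-methoxybenzoyl]-4-chloro-3-[(3,4-dimethoxyphenyl)methyl]butanoate (3R; equilibrating epimers at C2) | [K+].[O-]C(=O)C(OCc1ccccc1)([C@H](CCl)Cc1ccc(OC)c(OC)c1)C(=O)c1ccc(OCc2ccccc2)c(OC)c1 | intermediate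
21 | (3R,4S)-3-(benzyloxy)-3-[4-(benzyloxy)-3-methoxybenzoyl]-4-[(3,4-dimethoxyphenyl)methyl]oxolan-2-one | COc1cc(C(=O)[C@@]2(OCc3ccccc3)C(=O)OC[C@@H]2Cc2ccc(OC)c(OC)c2)ccc1OCc1ccccc1 | intermediate
22 | (3R,4S)-3-(benzyloxy)-3-{[4-(benzyloxy)-3-methoxyphenyl](hydroxy)methyl}-4-[(3,4-dimethoxyphenyl)methyl]oxolan-2-one (both carbinol epimers) | COc1cc(C(O)[C@@]2(OCc3ccccc3)C(=O)OC[C@@H]2Cc2ccc(OC)c(OC)c2)ccc1OCc1ccccc1 | intermediate
23 | trachelogenin, (3S,4S)-4-[(3,4-dimethoxyphenyl)methyl]-3-hydroxy-3-[(4-hydroxy-3-methoxyphenyl)methyl]oxolan-2-one | COc1cc(C[C@@]2(O)C(=O)OC[C@@H]2Cc2ccc(OC)c(OC)c2)ccc1O | target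

**Totals and risks**

Total step count: 10. Longest linear sequence: 10 steps (1 to 23); 13 and carbon dioxide enter at steps 6 and 8.

Steps most likely to fail:

1. Step 8 (labelled). What may go wrong: ring closure overtaking the loss and regain of CO2, so that the kinetic and possibly unselective carboxylation decides the configuration of the quaternary centre; or decarboxylation on warming followed by C- or O-alkylation of the enolate. Fallback (known chemistry, no CO2): set out from 12. Its potassium enolate (KHMDS, THF, −78 °C) is alkylated with commercial 4-(benzyloxy)-3-methoxybenzyl bromide, the halide entering trans to the C4 substituent as in the usual alkylation of β-substituted butyrolactone enolates, to give the dibenzyl ether of trachelogenin F1. Hydrogenolysis (H2, Pd/C, EtOAc) then returns to the route at 23.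

2. Step 10. What may go wrong: stalling of the hydrogenolysis at the hindered benzylic C–OH next to the quaternary carbon, or acid-induced ionisation there with a 1,2-shift once the neighbouring ether has been cleaved. Fallback by radical deoxygenation: set out from 22. PhOC(S)Cl, pyridine and DMAP give the O-phenyl thionocarbonate F2; Bu3SnH and AIBN in toluene at 90 °C remove the oxygen (Barton–McCombie deoxygenation) to give the dibenzyl ether F1 already described; neutral hydrogenolysis of its two benzyl ethers returns to the route at 23.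

3. Step 7. What may go wrong: reaction of 15 through its cyclic hemiketal, with sulfonylation and ionisation at the anomeric hydroxyl and loss to a dihydrofuran instead of substitution at the primary carbon. Fallback that opens the lactone before the aryl group is brought in, so that no γ-hydroxy ketone is formed: set out from 12. AlMe3 and MeONHMe·HCl in CH2Cl2 give the hydroxy Weinreb amide F3; Appel chlorination (PPh3, NCS) gives the chloro Weinreb amide F4; addition of aryllithium 14 at −78 °C (Weinreb ketone synthesis) returns to the route at 17 and bypasses step 6 as well.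

**Further compounds**

F1 | step 8 | (3S,4S)-3-(benzyloxy)-3-{[4-(benzyloxy)-3-methoxyphenyl]methyl}-4-[(3,4-dimethoxyphenyl)methyl]oxolan-2-one | COc1cc(C[C@@]2(OCc3ccccc3)C(=O)OC[C@@H]2Cc2ccc(OC)c(OC)c2)ccc1OCc1ccccc1
F2 | step 10 | O-phenyl thionocarbonate of 22 | COc1cc(C(OC(=S)Oc3ccccc3)[C@@]2(OCc3ccccc3)C(=O)OC[C@@H]2Cc2ccc(OC)c(OC)c2)ccc1OCc1ccccc1
F3 | step 7 | (2R,3S)-2-(benzyloxy)-3-[(3,4-dimethoxyphenyl)methyl]-4-hydroxy-N-methoxy-N-methylbutanamide | CON(C)C(=O)[C@H](OCc1ccccc1)[C@H](CO)Cc1ccc(OC)c(OC)c1
F4 | step 7 | (2R,3R)-2-(benzyloxy)-4-chloro-3-[(3,4-dimethoxyphenyl)methyl]-N-methoxy-N-methylbutanamide | CON(C)C(=O)[C@H](OCc1ccccc1)[C@H](CCl)Cc1ccc(OC)c(OC)c1
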